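**Strategy.** The target is assembled from its catechin terminus by three 4β→8 couplings, and the epicatechin unit next to that terminus is built de novo. Everything rests on cutting its ring C at O1–C8a and C4–C4a: 3,5-bis(benzyloxy)benzyne takes up the C2 alkoxide of an acyclic syn-aldol Weinreb amide (O1–C2–C3–C4, both stereocentres already set) at C8a, and the aryl anion at C4a acylates C4, closing the pyran in one operation. The step exploits the phloroglucinol pattern of ring A: the C5 oxygen beside C4a dictates where oxygen and carbon add. In-flask reduction gives a flavan-4-ol whose C4 epimers converge in the next coupling.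

Key step: step 7

Remark: usual flavan numbering is used (O1, C2, C3, C4, C4a, C5–C8, C8a; rings A, B, C). The flavan units are called unit 1 (top epicatechin) to unit 4 (terminal catechin); the unit built de novo is unit 3. Compounds 1, 2, 4, 7, 14 and 17 are assumed to be catalogue items.

Step 1
Reactants: 1 (S)-4-benzyloxazolidin-2-one; 2 (benzyloxy)acetyl chloride
Product: 3 (S)-4-benzyl-3-[(benzyloxy)acetyl]oxazolidin-2-one
Conditions: n-BuLi, THF, −78 °C; then 2, −78 °C to 0 °C
Reagents that add atoms: none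
Why: N-acylation of the lithiated oxazolidinone by the acid chloride; the auxiliary stereocentre is not touched.

Step 2
Reactants: 3 glycolate imide; 4 3,4-bis(benzyloxy)benzaldehyde
Product: 5 (S)-4-benzyl-3-{(2S,3R)-2-(benzyloxy)-3-[3,4-bis(benzyloxy)phenyl]-3-hydroxypropanoyl}oxazolidin-2-one (syn aldol)
Conditions: Bu2BOTf, Et3N, CH2Cl2, −78 °C to 0 °C; then 4, −78 °C to 0 °C; pH 7 buffer, MeOH, H2O2
Reagents that add atoms: none
Why: Evans syn-aldol reaction: the Z boron enolate reacts through a Zimmerman–Traxler chair with the aldehyde approaching anti to the benzyl group of the auxiliary, which should set the (2S,3R) syn pair that becomes C3 and C2 of unit 3.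

Step 3
Reactants: 5 syn-aldol imide
Product: 6 (2S,3R)-2-(benzyloxy)-3-[3,4-bis(benzyloxy)phenyl]-3-hydroxy-N-methoxy-N-methylpropanamide
Conditions: MeNHOMe·HCl, AlMe3, CH2Cl2, −20 °C to 0 °C
Reagents that add atoms: N,O-dimethylhydroxylamine hydrochloride, CNOC.Cl
Why: Weinreb transamination of the imide by the aluminium amide, assisted by the free β-hydroxyl, releases the auxiliary without touching either stereocentre.

Step 4
Reactants: 7 3,5-bis(benzyloxy)phenol
Product: 8 3,5-bis(benzyloxy)phenyl N-isopropylcarbamate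
Conditions: iPrNCO, Et3N (cat.), CH2Cl2, rt
Reagents that add atoms: isopropyl isocyanate, CC(C)N=C=O
Why: Base-catalysed addition of the phenol to the isocyanate installs a carbamate that serves as a removable directing group.

Step 5
Reactants: 8 aryl carbamate
Product: 9 3,5-bis(benzyloxy)-2-(trimethylsilyl)phenyl N-isopropylcarbamate
Conditions: TBSOTf, TMEDA, Et2O, 0 °C to rt; n-BuLi, TMEDA, −78 °C; TMSCl, −78 °C to rt; aq. NaHSO4 (brief)
Reagents that add atoms: chlorotrimethylsilane, C[Si](C)(C)Cl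
Why: Directed ortho-metalation by the carbamate (N-silylated in the flask) lithiates C2, which is flanked by the carbamate and a benzyloxy group (the two ortho positions are equivalent by symmetry), and the silyl chloride traps the aryllithium.

Step 6
Reactants: 9 ortho-silyl carbamate
Product: 10 3,5-bis(benzyloxy)-2-(trimethylsilyl)phenyl trifluoromethanesulfonate
Conditions: DBU, Et2NH, MeCN, 40 °C; then PhNTf2, rt
Reagents that add atoms: N-phenylbis(trifluoromethanesulfonimide), O=S(=O)(N(c1ccccc1)S(=O)(=O)C(F)(F)F)C(F)(F)F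
Why: E1cB cleavage of the N-monosubstituted carbamate (the isocyanate is trapped by Et2NH) gives the phenoxide, which is triflated in the same flask to the ortho-silylaryl triflate aryne precursor.

Step 7
Reactants: 6 hydroxy Weinreb amide; 10 silylaryl triflate
Product: 13 (2R,3R)-3,5,7-tris(benzyloxy)-2-[3,4-bis(benzyloxy)phenyl]chroman-4-ol (2,3-cis; both C4 epimers), via 3,5-bis(benzyloxy)benzyne 11 (not isolated), via 2,3-cis-flavan-4-one 12 (not isolated)
Conditions: KF, 18-crown-6, THF, 0 °C to rt (10 added slowly); then NaBH4, MeOH, −20 °C to 0 °C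
Reagents that add atoms: none
Why: Proposed new method: fluoride unmasks aryne 11 from 10 and, as a base, activates the C2 hydroxyl of 6; the oxygen adds to the aryne carbon remote from the flanking benzyloxy group (future C8a) because the C5 benzyloxy group beside the triple bond polarises it and stabilises the negative charge at the adjacent carbon (future C4a), and this aryl anion then attacks the Weinreb carbonyl (C4) in a 6-exo-trig closure that forms ring C. The closest known reaction type is the tandem aryne O-arylation/intramolecular acylation of salicylate esters to xanthones; here a secondary benzylic alkoxide replaces the phenoxide and a Weinreb amide replaces the ester. Ketone 12 is reduced by NaBH4 in the same flask, so that the base-sensitive 2,3-cis-3-alkoxyflavanone should not epimerise at C3 or open to a chalcone. The annulation creates no stereocentre: C2 and C3 come unchanged from the aldol (the O–C2 bond is never broken), which fixes the 2,3-cis epicatechin relationship, and the C4 carbinol centre is deliberately left uncontrolled because step 9 ionises it. The step needs regioselectivity (oxygen at C8a, carbon at C4a), secured by the single alkoxy group next to the aryne bond, and ring closure in preference to proton quench of the aryl anion, favoured by the six-membered transition state and the aprotic medium; slow addition of 10 should limit double arylation.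

Step 8
Reactants: 14 (+)-catechin
Product: 15 5,7,3',4'-tetra-O-benzyl-(+)-catechin
Conditions: BnBr, K2CO3, DMF, 0 °C to rt
Reagents that add atoms: benzyl bromide, BrCc1ccccc1
Why: Williamson etherification with a carbonate base alkylates the four phenols and leaves the much less acidic C3 alcohol free.

Step 9
Reactants: 13 flavan-4-ol (unit 3 electrophile); 15 tetra-O-benzylcatechin (3 equiv)
Product: 16 nona-O-benzyl dimer, 3,5,7,3',4'-penta-O-benzylepicatechin-(4β→8)-5,7,3',4'-tetra-O-benzylcatechin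
Conditions: TMSOTf (cat.), 4 Å MS, CH2Cl2, −78 °C to −40 °C
Reagents that add atoms: none
Why: Lewis-acid-promoted dehydrative Friedel–Crafts coupling of a flavan-4-ol: both C4 epimers of 13 lose the C4 hydroxyl as water (taken up by the sieves) to give the same benzylic cation stabilised by ring A, and C8 of 15 should attack anti to the pseudoaxial C3 benzyloxy group, so the new C4 centre is set 3,4-trans (4β) and the epimer mixture converges.

Step 10
Reactants: 17 (−)-epicatechin
Product: 18 5,7,3',4'-tetra-O-benzyl-(−)-epicatechin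
Conditions: BnBr, K2CO3, DMF, 0 °C to rt
Reagents that add atoms: benzyl bromide, BrCc1ccccc1
Why: Williamson etherification selective for the four phenols over the C3 alcohol, as in step 8.

Step 11
Reactants: 18 tetra-O-benzylepicatechin
Product: 19 4β-(2-ethoxyethoxy)-5,7,3',4'-tetra-O-benzylepicatechin
Conditions: DDQ, 2-ethoxyethanol, CH2Cl2, rt
Reagents that add atoms: 2-ethoxyethanol, CCOCCO
Why: DDQ benzylic oxidation (hydride abstraction at C4 of the electron-rich chroman) gives a quinone-methide-type cation that the alcohol should trap anti to the C3 hydroxyl, setting the 4β ether.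

Step 12
Reactants: 16 dimer nucleophile (2 equiv, excess recovered); 19 C4 electrophile
Product: 20 trideca-O-benzyl trimer, tetra-O-benzylepicatechin-(4β→8)-penta-O-benzylepicatechin-(4β→8)-tetra-O-benzylcatechin
Conditions: TMSOTf (cat.), CH2Cl2, −78 °C, slow addition of 19
Reagents that add atoms: none
Why: TMSOTf-catalysed Friedel–Crafts interflavan coupling: the C4 cation from 19 should be attacked by the free C8 of the ring A made in step 7 (the most accessible electron-rich position of 16) anti to the C3 hydroxyl, setting the 4β configuration.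

Step 13
Reactants: 20 trimer nucleophile (2 equiv, excess recovered); 19 C4 electrophile
Product: 21 heptadeca-O-benzyl tetramer, tetra-O-benzylepicatechin-(4β→8)-tetra-O-benzylepicatechin-(4β→8)-penta-O-benzylepicatechin-(4β→8)-tetra-O-benzylcatechin
Conditions: TMSOTf (cat.), CH2Cl2, −78 °C, slow addition of 19
Reagents that add atoms: none
Why: The same Friedel–Crafts interflavan coupling at C8 of the top unit of 20, with attack anti to the C3 hydroxyl of the cation setting the last 4β centre.

Step 14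
Reactants: 21 protected tetramer
Product: 22 epicatechin-(4β→8)-epicatechin-(4β→8)-epicatechin-(4β→8)-catechin (the target)
Conditions: H2 (1 atm), Pd(OH)2/C, THF/MeOH/H2O, rt
Reagents that add atoms: none
Why: Hydrogenolysis of all seventeen benzyl ethers (sixteen aryl, one alkyl) under neutral conditions should leave the interflavan bonds and every stereocentre untouched.

**Compound list**

1 | (S)-4-benzyloxazolidin-2-one | O=C1N[C@@H](Cc2ccccc2)CO1 | starting material
2 | (benzyloxy)acetyl chloride | O=C(Cl)COCc1ccccc1 | starting material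
3 | (S)-4-benzyl-3-[(benzyloxy)acetyl]oxazolidin-2-one | O=C(COCc1ccccc1)N1[C@@H](Cc2ccccc2)COC1=O | intermediate
4 | 3,4-bis(benzyloxy)benzaldehyde | O=Cc1ccc(OCc2ccccc2)c(OCc2ccccc2)c1 | starting material
5 | (S)-4-benzyl-3-{(2S,3R)-2-(benzyloxy)-3-[3,4-bis(benzyloxy)phenyl]-3-hydroxypropanoyl}oxazolidin-2-one | O[C@H](c1ccc(OCc2ccccc2)c(OCc2ccccc2)c1)[C@H](OCc1ccccc1)C(=O)N1[C@@H](Cc2ccccc2)COC1=O | intermediate
6 | (2S,3R)-2-(benzyloxy)-3-[3,4-bis(benzyloxy)phenyl]-3-hydroxy-N-methoxy-N-methylpropanamide | O[C@H](c1ccc(OCc2ccccc2)c(OCc2ccccc2)c1)[C@H](OCc1ccccc1)C(=O)N(C)OC | intermediate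
7 | 3,5-bis(benzyloxy)phenol | Oc1cc(OCc2ccccc2)cc(OCc2ccccc2)c1 | starting material
8 | 3,5-bis(benzyloxy)phenyl N-isopropylcarbamate | CC(C)NC(=O)Oc1cc(OCc2ccccc2)cc(OCc2ccccc2)c1 | intermediate
9 | 3,5-bis(benzyloxy)-2-(trimethylsilyl)phenyl N-isopropylcarbamate | CC(C)NC(=O)Oc1cc(OCc2ccccc2)cc(OCc2ccccc2)c1[Si](C)(C)C | intermediate
10 | 3,5-bis(benzyloxy)-2-(trimethylsilyl)phenyl trifluoromethanesulfonate | C[Si](C)(C)c1c(OCc2ccccc2)cc(OCc2ccccc2)cc1OS(=O)(=O)C(F)(F)F | intermediate
11 | 3,5-bis(benzyloxy)benzyne (not isolated) | C1#CC(OCc2ccccc2)=CC(OCc2ccccc2)=C1 | intermediate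
12 | (2R,3S)-3,5,7-tris(benzyloxy)-2-[3,4-bis(benzyloxy)phenyl]chroman-4-one, 2,3-cis (not isolated) | c1ccccc1COc1cc(OCc3ccccc3)c2c(c1)O[C@H](c1ccc(OCc3ccccc3)c(OCc3ccccc3)c1)[C@H](OCc1ccccc1)C2=O | intermediate
13 | (2R,3R)-3,5,7-tris(benzyloxy)-2-[3,4-bis(benzyloxy)phenyl]chroman-4-ol, 2,3-cis, both C4 epimers | c1ccccc1COc1cc(OCc3ccccc3)c2c(c1)O[C@H](c1ccc(OCc3ccccc3)c(OCc3ccccc3)c1)[C@H](OCc1ccccc1)C2O | intermediate
14 | (+)-catechin | Oc1cc(O)c2c(c1)O[C@H](c1ccc(O)c(O)c1)[C@@H](O)C2 | starting material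
15 | 5,7,3',4'-tetra-O-benzyl-(+)-catechin | c1ccccc1COc1cc(OCc3ccccc3)c2c(c1)O[C@H](c1ccc(OCc3ccccc3)c(OCc3ccccc3)c1)[C@@H](O)C2 | intermediate
16 | 3,5,7,3',4'-penta-O-benzylepicatechin-(4β→8)-5,7,3',4'-tetra-O-benzylcatechin | c1ccccc1COc1cc(OCc3ccccc3)c2c(c1)O[C@H](c1ccc(OCc3ccccc3)c(OCc3ccccc3)c1)[C@H](OCc1ccccc1)[C@H]2c1c(OCc3ccccc3)cc(OCc3ccccc3)c2c1O[C@H](c1ccc(OCc3ccccc3)c(OCc3ccccc3)c1)[C@@H](O)C2 | intermediate
17 | (−)-epicatechin | Oc1cc(O)c2c(c1)O[C@H](c1ccc(O)c(O)c1)[C@H](O)C2 | starting material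
18 | 5,7,3',4'-tetra-O-benzyl-(−)-epicatechin | c1ccccc1COc1cc(OCc3ccccc3)c2c(c1)O[C@H](c1ccc(OCc3ccccc3)c(OCc3ccccc3)c1)[C@H](O)C2 | intermediate
19 | 4β-(2-ethoxyethoxy)-5,7,3',4'-tetra-O-benzylepicatechin | c1ccccc1COc1cc(OCc3ccccc3)c2c(c1)O[C@H](c1ccc(OCc3ccccc3)c(OCc3ccccc3)c1)[C@H](O)[C@H]2OCCOCC | intermediate
20 | tetra-O-benzylepicatechin-(4β→8)-penta-O-benzylepicatechin-(4β→8)-tetra-O-benzylcatechin | c1ccccc1COc1cc(OCc3ccccc3)c2c(c1)O[C@H](c1ccc(OCc3ccccc3)c(OCc3ccccc3)c1)[C@H](O)[C@H]2c1c(OCc3ccccc3)cc(OCc3ccccc3)c2c1O[C@H](c1ccc(OCc3ccccc3)c(OCc3ccccc3)c1)[C@H](OCc1ccccc1)[C@H]2c1c(OCc3ccccc3)cc(OCc3ccccc3)c2c1O[C@H](c1ccc(OCc3ccccc3)c(OCc3ccccc3)c1)[C@@H](O)C2 | intermediate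
21 | tetra-O-benzylepicatechin-(4β→8)-tetra-O-benzylepicatechin-(4β→8)-penta-O-benzylepicatechin-(4β→8)-tetra-O-benzylcatechin | c1ccccc1COc1cc(OCc3ccccc3)c2c(c1)O[C@H](c1ccc(OCc3ccccc3)c(OCc3ccccc3)c1)[C@H](O)[C@H]2c1c(OCc3ccccc3)cc(OCc3ccccc3)c2c1O[C@H](c1ccc(OCc3ccccc3)c(OCc3ccccc3)c1)[C@H](O)[C@H]2c1c(OCc3ccccc3)cc(OCc3ccccc3)c2c1O[C@H](c1ccc(OCc3ccccc3)c(OCc3ccccc3)c1)[C@H](OCc1ccccc1)[C@H]2c1c(OCc3ccccc3)cc(OCc3ccccc3)c2c1O[C@H](c1ccc(OCc3ccccc3)c(OCc3ccccc3)c1)[C@@H](O)C2 | intermediate
22 | epicatechin-(4β→8)-epicatechin-(4β→8)-epicatechin-(4β→8)-catechin, the fully deprotected tetramer | Oc1cc(O)c2c(c1)O[C@H](c1ccc(O)c(O)c1)[C@H](O)[C@H]2c1c(O)cc(O)c2c1O[C@H](c1ccc(O)c(O)c1)[C@H](O)[C@H]2c1c(O)cc(O)c2c1O[C@H](c1ccc(O)c(O)c1)[C@H](O)[C@H]2c1c(O)cc(O)c2c1O[C@H](c1ccc(O)c(O)c1)[C@@H](O)C2 | target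

**Step count.** Total: 14 steps. Longest linear sequence: 8 steps (steps 1, 2, 3, 7, 9, 12, 13, 14).

**Steps most likely to fail**

1. Step 7 (aryne annulation). The aryl anion may be protonated before it closes the ring, giving plain O-arylation. The alkoxide of 6 may also fragment by retro-aldol cleavage, or the cis ketone may epimerise at C3 before it is reduced. The fallback uses known chemistry and gives up the de novo construction of ring C. It sets out from 18, whose C3 hydroxyl is benzylated (NaH, BnBr, DMF, 0 °C) to 3,5,7,3',4'-penta-O-benzylepicatechin F1. DDQ oxidation in the presence of 2-ethoxyethanol (CH2Cl2, rt) should then give 4β-(2-ethoxyethoxy)-penta-O-benzylepicatechin F2. TMSOTf-catalysed coupling of F2 with excess 15 (CH2Cl2, −78 °C) comes back to the route at 16.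

2. Step 13 (last chain extension). The electrophile may self-condense through its own free C8, and the large nucleophile may be attacked at C6 positions, so that oligomer mixtures form. The fallback blocks the electrophile. It sets out from 18, which NBS (CH2Cl2, −78 °C) should brominate at C8 to 8-bromo-5,7,3',4'-tetra-O-benzylepicatechin F3. DDQ and 2-ethoxyethanol convert F3 into 8-bromo-4β-(2-ethoxyethoxy)-tetra-O-benzylepicatechin F4, which cannot self-condense at C8. Equimolar TMSOTf-catalysed coupling of F4 with 20 should give the 8-bromo heptadeca-O-benzyl tetramer F5. Hydrogenolysis of F5 in the presence of Et3N (H2, Pd(OH)2/C, THF/MeOH/H2O) removes the bromine together with the benzyl groups and comes back to the route at 22.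

3. Step 5 (ortho-silylation). Lithiation of a benzylic ether position with Wittig rearrangement may compete with ortho-metalation, and the electron-rich arylsilane may lose its silyl group on acidic work-up. The fallback replaces deprotonation by halogen–metal exchange. It sets out from 7, which amine-catalysed ortho-bromination (NBS, iPr2NH cat., CH2Cl2, −78 °C to 0 °C) should convert into 2-bromo-3,5-bis(benzyloxy)phenol F6. Silylation with HMDS (THF, reflux) gives [2-bromo-3,5-bis(benzyloxy)phenoxy]trimethylsilane F7. Bromine–lithium exchange (n-BuLi, THF, −78 °C) triggers a retro-Brook O-to-C silyl shift, and triflation of the resulting phenoxide with Tf2O comes back to the route at 10.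

**Further compounds**

F1 | step 7 | 3,5,7,3',4'-penta-O-benzylepicatechin | c1ccccc1COc1cc(OCc3ccccc3)c2c(c1)O[C@H](c1ccc(OCc3ccccc3)c(OCc3ccccc3)c1)[C@H](OCc1ccccc1)C2
F2 | step 7 | 4β-(2-ethoxyethoxy)-3,5,7,3',4'-penta-O-benzylepicatechin | c1ccccc1COc1cc(OCc3ccccc3)c2c(c1)O[C@H](c1ccc(OCc3ccccc3)c(OCc3ccccc3)c1)[C@H](OCc1ccccc1)[C@H]2OCCOCC
F3 | step 13 | 8-bromo-5,7,3',4'-tetra-O-benzylepicatechin | c1ccccc1COc1cc(OCc3ccccc3)c2c(c1Br)O[C@H](c1ccc(OCc3ccccc3)c(OCc3ccccc3)c1)[C@H](O)C2
F4 | step 13 | 8-bromo-4β-(2-ethoxyethoxy)-5,7,3',4'-tetra-O-benzylepicatechin | c1ccccc1COc1cc(OCc3ccccc3)c2c(c1Br)O[C@H](c1ccc(OCc3ccccc3)c(OCc3ccccc3)c1)[C@H](O)[C@H]2OCCOCC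
F5 | step 13 | 8-bromo heptadeca-O-benzyl tetramer (bromine at C8 of unit 1) | c1ccccc1COc1cc(OCc3ccccc3)c2c(c1Br)O[C@H](c1ccc(OCc3ccccc3)c(OCc3ccccc3)c1)[C@H](O)[C@H]2c1c(OCc3ccccc3)cc(OCc3ccccc3)c2c1O[C@H](c1ccc(OCc3ccccc3)c(OCc3ccccc3)c1)[C@H](O)[C@H]2c1c(OCc3ccccc3)cc(OCc3ccccc3)c2c1O[C@H](c1ccc(OCc3ccccc3)c(OCc3ccccc3)c1)[C@H](OCc1ccccc1)[C@H]2c1c(OCc3ccccc3)cc(OCc3ccccc3)c2c1O[C@H](c1ccc(OCc3ccccc3)c(OCc3ccccc3)c1)[C@@H](O)C2
F6 | step 5 | 2-bromo-3,5-bis(benzyloxy)phenol | Oc1cc(OCc2ccccc2)cc(OCc2ccccc2)c1Br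
F7 | step 5 | [2-bromo-3,5-bis(benzyloxy)phenoxy]trimethylsilane | C[Si](C)(C)Oc1cc(OCc2ccccc2)cc(OCc2ccccc2)c1Br
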